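Two questions hang on one flask: how the rate at 20 % conversion changes when the charge of E is doubled, and when it is cut.

| setting | zeta | beta | flask |
|---|---|---|---|
| G | 0.50 mM | 0.50 mM | 0.50 mM |
| J | 0.017 mM | 0.038 mM | 0.0250 mM |
| E | 2.6 µM | 2.6 µM | 2.6 µM |
| remark | run made earlier | run made earlier |  |

- zeta (time / min: X / %, G / %): 1.00: 87.3, 12.0; 3.00: 100.2, 0.7; 5.00: 99.3, 0.2; 8.00: 99.3, 0.1; 12.0: 99.2, 1.4; 15.0: 100.8, 0.6
- beta (time / min: X / %, G / %): 2.50: 72.3, 26.9; 5.00: 73.5, 25.8; 8.00: 74.1, 25.5; 10.0: 73.8, 24.9; 12.0: 73.9, 25.9; 15.0: 73.7, 26.3

(each reading ± 0.5 percentage points)

* factor on the rate of making X when 20 % of the G are converted if E is charged twice over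
* factor on the rate when 20 % of the G are converted if E is charged at 0.50 µM instead

- the numbers in the tables scatter with a standard deviation of 0.5 percentage points
- steps that have been proposed: G + E -> D; D -> E + X; D + J -> L
- no earlier run changes the charge of E; that part of a forecast is a guess

The earlier runs differ in c(J). Zeta ends with X near the whole charge, but beta stands flat from its reading at 5.00 min on, with 26.3 % of the G still there at the last reading, so its catalyst has stopped working.

One chemist holds that rate simply follows the charge, which gives factors of 2 and 0.192. The other, whose side I take, holds that each pass through D risks capture by J, so the loss counts per X made, whatever the charge.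

Beta made 369 µM and, on her view, lost its whole 2.6 µM, while c(J) fell by that amount. This gives 5210 µM: the capture constant, X made times mean c(J) over catalyst lost, a selectivity factor between release and capture. For zeta it puts the loss at full conversion at 1.63 µM, less than the 2.6 µM charged, and zeta finished.

In the flask, 100 µM of X at 0.0250 mM of J costs 0.480 µM. Taking c(J) at its mean is the small correction, and it gives 0.475 µM.

At fixed c(G), working catalyst divides between E and D in the same proportion at any amount. So rate goes as charge minus loss, and I reckon 2.22 and 0.0116. With this loss held fixed, the first chemist is right for charges far above it, but 0.50 µM stands barely above it.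

The forecast, on the same side, gave 2.22 and 0.012, calling the small charge “barely alive, so it is very sensitive”. The flask gives 2.23 and 0.0116.

    G + E → D (k = 31000 M⁻¹ s⁻¹)
    D → E + X (k = 14.0 s⁻¹)
    D + J → L (k = 2700 M⁻¹ s⁻¹)

In this flask a D goes on to E + X at 840 min⁻¹ and into L at 4.0 min⁻¹ with J as charged, 207 times slower, and the capture constant prices the whole G at 2.28 µM of the 2.6 µM charged, while L stands at 88.0 % and E at 12.0 % after 15.0 min. In the flask charged with 0.50 µM, L at the same conversion is 95.0 % of the catalyst, which is 0.475 µM.

The data were computed with made-up constants; scatter was added.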